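**Assumption:** the target SMILES contains no stereocentres (the molecule is achiral), so there is no enantiomer to control and no stereo-setting step is needed. The new step (Step 8) is a proposal and has not been run.

## Retrosynthetic overview

1. The target comes from one global hydrogenolysis of a tetra-benzyl tridepside (three OBn on ring A, benzyl ester on ring C).
2. The B–C depside bond is made by 4-O-selective acylation of benzyl orsellinate with an A–B carboxylic acid, itself obtained by Pinnick oxidation of an A–B aldehyde.
3. The A–B depside bond is made by the new step: a Pd-catalysed three-component carbonylative coupling of a ring-A aryl iodide, CO and the ring-B phenol-aldehyde.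
4. The ring-A iodide comes from 2,4-dihydroxy-6-methylbenzaldehyde by benzylation, Dakin oxidation, benzylation and para-iodination; ring B comes from the same aldehyde by 4-O-allylation, 2-O-methylation and deallylation.
5. No ring is constructed; all three benzene rings are purchased and joined in the order A+B, then C.

## Route

**Step 1**
Reactants: 1, 2,4-dihydroxy-6-methylbenzaldehyde
Product: 2, 2,4-bis(benzyloxy)-6-methylbenzaldehyde
Conditions: BnBr (2.5 equiv), K2CO3, DMF, 60 °C
Reagents that add atoms: benzyl bromide, BrCc1ccccc1
Why: Williamson etherification; K2CO3/DMF with warming alkylates both the free 4-OH and the hydrogen-bonded 2-OH.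

**Step 2**
Reactants: 2, 2,4-bis(benzyloxy)-6-methylbenzaldehyde
Product: 3, 2,4-bis(benzyloxy)-6-methylphenol
Conditions: mCPBA, CH2Cl2, 0 °C to rt; then K2CO3, MeOH, rt
Reagents that add atoms: mCPBA, OOC(=O)c1cccc(Cl)c1 (one O)
Why: Dakin-type Baeyer–Villiger oxidation; the electron-rich aryl group migrates to give the aryl formate, which is methanolysed to the phenol, and benzyl ethers are inert to the peracid.

**Step 3**
Reactants: 3, 2,4-bis(benzyloxy)-6-methylphenol
Product: 4, 1,2,5-tris(benzyloxy)-3-methylbenzene
Conditions: BnBr, K2CO3, DMF, 60 °C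
Reagents that add atoms: benzyl bromide, BrCc1ccccc1
Why: Williamson etherification of the phenoxide, done promptly to cap the oxidation-prone hydroquinone monoether.

**Step 4**
Reactants: 4, 1,2,5-tris(benzyloxy)-3-methylbenzene
Product: 5, 1,2,5-tris(benzyloxy)-4-iodo-3-methylbenzene (iodine on the carbon between the methyl-bearing carbon and C5–OBn)
Conditions: NIS (1.0 equiv), TFA (cat.), MeCN, 0 °C
Reagents that add atoms: N-iodosuccinimide, O=C1CCC(=O)N1I
Why: Electrophilic aromatic iodination; a 1,2,4-trioxygenated benzene reacts at the position para to one OR and ortho to another (here C4, next to the methyl), as in halogenation of 1,2,4-trimethoxybenzene and orcinol dimethyl ether, while C6 between two OBn groups is more shielded.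

**Step 5**
Reactants: 1, 2,4-dihydroxy-6-methylbenzaldehyde
Product: 6, 4-(allyloxy)-2-hydroxy-6-methylbenzaldehyde
Conditions: allyl bromide (1.1 equiv), K2CO3 (1.1 equiv), acetone, rt
Reagents that add atoms: allyl bromide, C=CCBr
Why: Regioselective Williamson etherification; the 2-OH is tied up in a hydrogen bond to the formyl group, so one equivalent of base and halide alkylates only the free, more acidic 4-OH.

**Step 6**
Reactants: 6, 4-(allyloxy)-2-hydroxy-6-methylbenzaldehyde
Product: 7, 4-(allyloxy)-2-methoxy-6-methylbenzaldehyde
Conditions: MeI, K2CO3, DMF, 40 °C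
Reagents that add atoms: iodomethane, CI
Why: Williamson methylation of the remaining chelated phenol under slightly more forcing conditions; the allyl ether is stable (no Claisen rearrangement at this temperature).

**Step 7**
Reactants: 7, 4-(allyloxy)-2-methoxy-6-methylbenzaldehyde
Product: 8, 4-hydroxy-2-methoxy-6-methylbenzaldehyde
Conditions: Pd(PPh3)4 (2 mol%), K2CO3, MeOH, rt
Reagents that add atoms: none
Why: Tsuji–Trost-type deallylation; Pd(0) ionises the aryl allyl ether to a π-allyl complex that is trapped by methanol, leaving the aldehyde and methyl ether untouched.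

**Step 8 (proposed new transformation)**
Reactants: 5, 1,2,5-tris(benzyloxy)-4-iodo-3-methylbenzene; 8, 4-hydroxy-2-methoxy-6-methylbenzaldehyde (1.2 equiv); 9, carbon monoxide
Product: 10, 4-formyl-3-methoxy-5-methylphenyl 2,4,5-tris(benzyloxy)-6-methylbenzoate
Conditions: Pd(OAc)2 (5 mol%), Xantphos (7.5 mol%), iPr2NEt (2 equiv), CO (5 bar), toluene, 90 °C
Reagents that add atoms: carbon monoxide (9), [C-]#[O+]
Why: Proposed new method: a carbonylative depside coupling, i.e. Pd-catalysed aryloxycarbonylation applied to a di-ortho-substituted, tri-oxygenated aryl iodide and a formyl-bearing phenol, which creates the aryl–C(=O) bond and the depside C(=O)–O bond in one step. Oxidative addition of the C–I bond is followed by CO insertion, which is favoured by relief of ortho strain; the acidic para-formyl phenol (pKa about 8) is deprotonated by the amine and binds Pd as phenoxide; acyl–OAr reductive elimination is promoted by the wide-bite-angle ligand and by the congestion of the 2,6-disubstituted aroyl group; the hindered aryl ester product resists further transesterification. The closest known reaction type is Pd-catalysed alkoxy-/aryloxycarbonylation of simple aryl halides with alcohols or phenols (Heck-type carbonylation).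

**Step 9**
Reactants: 10, 4-formyl-3-methoxy-5-methylphenyl 2,4,5-tris(benzyloxy)-6-methylbenzoate
Product: 11, 2-methoxy-6-methyl-4-{[2,4,5-tris(benzyloxy)-6-methylbenzoyl]oxy}benzoic acid
Conditions: NaClO2, NaH2PO4, 2-methyl-2-butene (excess), t-BuOH/THF/H2O, rt
Reagents that add atoms: sodium chlorite, [Na+].[O-]Cl=O (one O)
Why: Pinnick oxidation; chlorous acid oxidises the hindered aldehyde at pH about 4, where the depside ester and benzyl ethers are stable, and the alkene scavenges HOCl so the electron-rich ring A is not chlorinated.

**Step 10**
Reactants: 12, orsellinic acid (2,4-dihydroxy-6-methylbenzoic acid)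
Product: 13, benzyl 2,4-dihydroxy-6-methylbenzoate (benzyl orsellinate)
Conditions: BnBr (1.05 equiv), KHCO3, DMF, rt
Reagents that add atoms: benzyl bromide, BrCc1ccccc1
Why: Chemoselective carboxylate O-alkylation; bicarbonate deprotonates only the CO2H and not the phenols, and room temperature avoids decarboxylation.

**Step 11**
Reactants: 11, the A–B acid; 13, benzyl orsellinate
Product: 14, benzyl 2-hydroxy-6-methyl-4-[(2-methoxy-6-methyl-4-{[2,4,5-tris(benzyloxy)-6-methylbenzoyl]oxy}benzoyl)oxy]benzoate
Conditions: TFAA, toluene, rt
Reagents that add atoms: none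
Why: Depside esterification through the mixed trifluoroacetic anhydride (aroyl-cation-like activation suited to 2,6-disubstituted electron-rich benzoic acids); only the 4-OH of 13 is acylated because the 2-OH is hydrogen-bonded to the ester carbonyl and hindered.

**Step 12**
Reactants: 14, the tetra-benzyl tridepside
Product: 15, 2-hydroxy-6-methyl-4-[(2-methoxy-6-methyl-4-{[2,4,5-trihydroxy-6-methylbenzoyl]oxy}benzoyl)oxy]benzoic acid
Conditions: H2 (1 atm), 10% Pd/C, EtOAc/THF, rt; filter and concentrate under Ar
Reagents that add atoms: none
Why: Catalytic hydrogenolysis removes the three benzyl ethers and the benzyl ester while aryl (depside) esters and the aryl methyl ether are inert; a non-alcoholic solvent avoids transesterification and inert work-up protects the hydroxyquinol ring A from air oxidation.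

## Compound list

1 | 2,4-dihydroxy-6-methylbenzaldehyde | Cc1cc(O)cc(O)c1C=O | starting material
2 | 2,4-bis(benzyloxy)-6-methylbenzaldehyde | Cc1cc(OCc2ccccc2)cc(OCc2ccccc2)c1C=O | intermediate
3 | 2,4-bis(benzyloxy)-6-methylphenol | Cc1cc(OCc2ccccc2)cc(OCc2ccccc2)c1O | intermediate
4 | 1,2,5-tris(benzyloxy)-3-methylbenzene | Cc1cc(OCc2ccccc2)cc(OCc2ccccc2)c1OCc1ccccc1 | intermediate
5 | 1,2,5-tris(benzyloxy)-4-iodo-3-methylbenzene | Cc1c(I)c(OCc2ccccc2)cc(OCc2ccccc2)c1OCc1ccccc1 | intermediate
6 | 4-(allyloxy)-2-hydroxy-6-methylbenzaldehyde | Cc1cc(OCC=C)cc(O)c1C=O | intermediate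
7 | 4-(allyloxy)-2-methoxy-6-methylbenzaldehyde | COc1cc(OCC=C)cc(C)c1C=O | intermediate
8 | 4-hydroxy-2-methoxy-6-methylbenzaldehyde | COc1cc(O)cc(C)c1C=O | intermediate
9 | carbon monoxide | [C-]#[O+] | starting material
10 | 4-formyl-3-methoxy-5-methylphenyl 2,4,5-tris(benzyloxy)-6-methylbenzoate | COc1cc(OC(=O)c2c(OCc3ccccc3)cc(OCc3ccccc3)c(OCc3ccccc3)c2C)cc(C)c1C=O | intermediate
11 | 2-methoxy-6-methyl-4-{[2,4,5-tris(benzyloxy)-6-methylbenzoyl]oxy}benzoic acid | COc1cc(OC(=O)c2c(OCc3ccccc3)cc(OCc3ccccc3)c(OCc3ccccc3)c2C)cc(C)c1C(=O)O | intermediate
12 | orsellinic acid (2,4-dihydroxy-6-methylbenzoic acid) | Cc1cc(O)cc(O)c1C(=O)O | starting material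
13 | benzyl 2,4-dihydroxy-6-methylbenzoate | Cc1cc(O)cc(O)c1C(=O)OCc1ccccc1 | intermediate
14 | benzyl 2-hydroxy-6-methyl-4-[(2-methoxy-6-methyl-4-{[2,4,5-tris(benzyloxy)-6-methylbenzoyl]oxy}benzoyl)oxy]benzoate | COc1cc(OC(=O)c2c(OCc3ccccc3)cc(OCc3ccccc3)c(OCc3ccccc3)c2C)cc(C)c1C(=O)Oc1cc(C)c(C(=O)OCc2ccccc2)c(O)c1 | intermediate
15 | 2-hydroxy-6-methyl-4-[(2-methoxy-6-methyl-4-{[2,4,5-trihydroxy-6-methylbenzoyl]oxy}benzoyl)oxy]benzoic acid | COc1cc(OC(=O)c2c(O)cc(O)c(O)c2C)cc(C)c1C(=O)Oc1cc(C)c(C(=O)O)c(O)c1 | target

## Summary

Total step count: 12.
Longest linear sequence: 8 steps (Steps 1, 2, 3, 4, 8, 9, 11, 12; from compound 1 to 15).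

Three steps most likely to fail, each with a fallback that changes the approach:

1. **Step 8 (proposed new carbonylative depside coupling).** The hindered acyl-Pd intermediate may not undergo C–O bond formation, or proto-deiodination may dominate. Fallback with known chemistry: convert iodide 5 to 2,4,5-tris(benzyloxy)-6-methylbenzoic acid by halogen–metal exchange (n-BuLi, THF, −78 °C) and CO2 quench, or by Vilsmeier–Haack formylation of 4 followed by Pinnick oxidation. Then esterify with phenol 8 by the classical TFAA/toluene depside method to reach 10.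

2. **Step 11 (B–C esterification of the hindered, ester-bearing acid 11; 4-OH versus 2-OH selectivity).** Fallback: reverse the assembly order. Oxidise 7 to 4-(allyloxy)-2-methoxy-6-methylbenzoic acid, couple it as the acid chloride to 13 (a small, robust acid that tolerates forcing conditions), remove the allyl group with Pd(0), and attach ring A last to the resulting B–C phenol.

3. **Step 4 (regioselective mono-iodination of 4; risk of C6 iodination or di-iodination).** Fallback: install the carboxyl carbon before the third oxygen. Start from methyl orsellinate, carry out an Elbs persulfate hydroxylation (para to the 2-OH, giving the 5-OH), tribenzylate and saponify to the ring-A acid, then couple it to 8 with TFAA. This removes the need for an aryl iodide.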